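The route rests on opening ring B at C5–C10 and C8–C9 (labdane numbering), the two bonds on either side of C9–C10. Quaternary C10 with methyl C20 and C9 with C11 then form an (E)-3-methyl-2-enoate, and C5–C8 a 1-silyloxydiene whose C8 oxygen is later exchanged for the C17 methylene. One intramolecular Diels–Alder reaction of the open-chain trienoate makes both bonds, closes rings A and B as a trans-fused octalin and sets C5, C8, C9 and C10 under control of a single silyloxy stereocenter at C2. The precursor is a methyl (2E,8E,10E)-undecatrienoate with the C4 gem-dimethyl group, an (R)-configured C2 silyl ether and a triethylsilyl dienol ether terminus.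

Key step: step 7

Remarks on the chemistry:
- Bicyclic compounds are named on the labdane skeleton with labdane numbering and the normal labdane configuration (5α-H, 9α-H, 10β-CH3 = C20); β is the face of C20.
- 2,2-Dimethylpent-4-enal, allenylboronic acid pinacol ester, crotonaldehyde and methyl hydrogen (R)-3-methylglutarate are assumed to be purchasable.
- The carbinol carbon that becomes C2 is not touched between step 2 and step 17. Its descriptor changes from S to R in step 6 only because the priorities of its neighbors change.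
- C2 is carried as a tert-butyldiphenylsilyl (TBDPS) ether and C8 as a triethylsilyl ether, so that C8 can be unmasked first with a wide margin.
- The facial sense assigned to the catalyst in step 2 rests on analogy with its reported allyl- and allenylborations and would be confirmed on the alcohol from step 2 (Mosher esters).

Step 1
Reactants: 1 2,2-dimethylpent-4-enal
Product: 3 3,3-dimethylhex-5-enal, via methyl enol ether 2 (not isolated)
Conditions: Ph3P(CH2OMe)Cl, KOt-Bu, THF, 0 °C to rt; then 2 M HCl, THF, rt
Reagents that add atoms: (methoxymethyl)triphenylphosphonium chloride, COC[P+](c1ccccc1)(c1ccccc1)c1ccccc1.[Cl-]; water, O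
Why: Wittig methoxymethylenation of the non-enolizable α-quaternary aldehyde followed by acid hydrolysis of the enol ether is a standard one-carbon homologation, the remote terminal alkene is inert to both stages, and no stereocenter is formed.

Step 2
Reactants: 3 3,3-dimethylhex-5-enal; 4 allenylboronic acid pinacol ester
Product: 6 (4S)-6,6-dimethylnon-8-en-1-yn-4-ol, via pinacol borate 5 (not isolated)
Conditions: (R)-3,3'-bis(2,4,6-triisopropylphenyl)-1,1'-binaphthyl-2,2'-diyl hydrogen phosphate (10 mol%), 4 Å molecular sieves, toluene, −20 °C; aq. NaHCO3 work-up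
Reagents that add atoms: none
Why: Chiral phosphoric acid-catalyzed allenylboration (SE2' propargylation through a closed six-membered chair transition state in which the acid binds the boronate oxygen and the formyl hydrogen) should, by analogy with the Re-face selectivity of this catalyst in allyl- and allenylborations of aldehydes, deliver the propargyl group to the Re face of 3 and so set the (4S) carbinol center.

Step 3
Reactants: 6 (4S)-6,6-dimethylnon-8-en-1-yn-4-ol
Product: 7 tert-butyl{[(4S)-6,6-dimethylnon-8-en-1-yn-4-yl]oxy}diphenylsilane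
Conditions: TBDPSCl, imidazole, DMAP (cat.), DMF, rt
Reagents that add atoms: tert-butyl(chloro)diphenylsilane, CC(C)(C)[Si](Cl)(c1ccccc1)c1ccccc1
Why: Imidazole-promoted silylation of the secondary alcohol installs a bulky ether that tolerates organoaluminium reagents, heat and the later acidic removal of the C8 triethylsilyl ether, and that sits equatorially in the key step.

Step 4
Reactants: 7 tert-butyl{[(4S)-6,6-dimethylnon-8-en-1-yn-4-yl]oxy}diphenylsilane
Product: 9 methyl (2E,5S)-5-(tert-butyldiphenylsilyloxy)-3,7,7-trimethyldeca-2,9-dienoate, via alkenylalane 8 (not isolated)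
Conditions: AlMe3 (3 equiv), Cp2ZrCl2 (25 mol%), CH2Cl2, 0 °C to rt; then ClCO2Me, 0 °C to rt
Reagents that add atoms: trimethylaluminium, C[Al](C)C; methyl chloroformate, COC(=O)Cl
Why: Negishi zirconium-catalyzed carboalumination adds methyl and aluminium syn across the terminal alkyne with the metal at the terminus while the isolated alkene is left alone, and acylation of the alkenylalane by the chloroformate with retention fixes the (2E) trisubstituted enoate.

Step 5
Reactants: 9 methyl (2E,5S)-5-(tert-butyldiphenylsilyloxy)-3,7,7-trimethyldeca-2,9-dienoate; 10 (E)-but-2-enal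
Product: 11 methyl (2E,5S,9E)-5-(tert-butyldiphenylsilyloxy)-3,7,7-trimethyl-11-oxoundeca-2,9-dienoate
Conditions: second-generation Hoveyda–Grubbs catalyst RuCl2(H2IMes)(=CH-C6H4-2-O-i-Pr) (3 mol%), 10 (5 equiv), CH2Cl2, 40 °C
Reagents that add atoms: none
Why: Olefin cross-metathesis of the monosubstituted terminal alkene with excess crotonaldehyde is a reliable E-selective route to enals, and the trisubstituted electron-poor enoate does not take part.

Step 6
Reactants: 11 methyl (2E,5S,9E)-5-(tert-butyldiphenylsilyloxy)-3,7,7-trimethyl-11-oxoundeca-2,9-dienoate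
Product: 12 methyl (2E,5R,8E,10E)-5-(tert-butyldiphenylsilyloxy)-3,7,7-trimethyl-11-(triethylsilyloxy)undeca-2,8,10-trienoate
Conditions: Et3SiOTf, Et3N, CH2Cl2, −78 to 0 °C
Reagents that add atoms: triethylsilyl trifluoromethanesulfonate, CC[Si](CC)(CC)OS(=O)(=O)C(F)(F)F
Why: Soft dienolization (O-silylation of the enal followed by γ-deprotonation with the amine) gives the 1-silyloxydiene, the s-trans enal leading to the (10E) enol ether and the bulky quaternary substituent to the (8E) alkene, while the far less readily silylated enoate is untouched.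

Step 7
Reactants: 12 methyl (2E,5R,8E,10E)-5-(tert-butyldiphenylsilyloxy)-3,7,7-trimethyl-11-(triethylsilyloxy)undeca-2,8,10-trienoate
Product: 13 methyl 2α-(tert-butyldiphenylsilyloxy)-8β-(triethylsilyloxy)-12,13,14,15,16,17-hexanorlabd-6-en-11-oate
Conditions: toluene (0.01 M), BHT (cat.), N,O-bis(trimethylsilyl)acetamide (0.1 equiv), 180 °C, sealed tube
Reagents that add atoms: none
Why: A concerted, asynchronous [4+2] cycloaddition in which the electron-rich (E,E)-1-silyloxydiene C5=C6–C7=C8 adds suprafacially to the (E)-enoate C9=C10, its nucleophilic terminus C5 bonding to the β-carbon C10 and C8 to C9, the orientation that both the tether and the polarity demand. The closest known reaction type is the type 1 intramolecular Diels–Alder reaction of (E,E,E)-1,7,9-decatrienoates, which gives trans-fused octalins including ones with an angular methyl group. Ring B (six-membered) is the cyclohexene created by the cycloaddition itself, and ring A (six-membered) closes at the same moment because the new C5–C10 bond joins the two ends of the four-atom tether C1–C4, which adopts a chair. C9 and C10 keep the cis relation of ester and methyl given by the E-enoate, C8 follows from the E-enol ether together with the endo position of the ester (silyloxy cis to ester), C5 is set trans to C20 by the ester-endo, tether-anti arrangement, and the absolute sense comes from C2, whose silyloxy group stays equatorial on the forming chair because an axial group would meet the C19 and C20 methyl groups. The step needs trans over cis ring fusion and one face of the diene: the endo preference of the ester is expected to provide the first, the single C2 stereocenter provides the second, and the C4 gem-dimethyl group favors the coiled reactive conformer.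

Step 8
Reactants: 13 methyl 2α-(tert-butyldiphenylsilyloxy)-8β-(triethylsilyloxy)-12,13,14,15,16,17-hexanorlabd-6-en-11-oate
Product: 14 2α-(tert-butyldiphenylsilyloxy)-8β-(triethylsilyloxy)-12,13,14,15,16,17-hexanorlabd-6-en-11-ol
Conditions: i-Bu2AlH (3 equiv), CH2Cl2, −78 to 0 °C; aq. potassium sodium tartrate
Reagents that add atoms: none
Why: Aluminium hydride reduction of the hindered ester to the primary alcohol passes through a weakly basic aluminium alkoxide, so the neighboring C8 silyl ether is expected neither to migrate nor to be cleaved.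

Step 9
Reactants: 14 2α-(tert-butyldiphenylsilyloxy)-8β-(triethylsilyloxy)-12,13,14,15,16,17-hexanorlabd-6-en-11-ol
Product: 15 2α-(tert-butyldiphenylsilyloxy)-8β-(triethylsilyloxy)-12,13,14,15,16,17-hexanorlabd-6-en-11-al
Conditions: Dess–Martin periodinane, NaHCO3, CH2Cl2, 0 °C to rt
Reagents that add atoms: none
Why: Dess–Martin oxidation under buffered, non-basic conditions should give the aldehyde without epimerizing C9 or eliminating the β-silyloxy group.

Step 10
Reactants: 16 (3R)-5-methoxy-3-methyl-5-oxopentanoic acid
Product: 18 methyl (3S)-4-iodo-3-methylbutanoate, via acyl hypoiodite 17 (not isolated)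
Conditions: PhI(OAc)2, I2, benzene, hν (tungsten lamp), reflux
Reagents that add atoms: iodine, II
Why: Suárez iododecarboxylation (homolysis of the acyl hypoiodite, loss of CO2 and iodine transfer to the primary radical) shortens the chain by one carbon without touching the methyl-bearing stereocenter, whose descriptor changes from R to S only through the priorities.

Step 11
Reactants: 18 methyl (3S)-4-iodo-3-methylbutanoate
Product: 19 [(2S)-4-methoxy-2-methyl-4-oxobutyl]triphenylphosphonium iodide
Conditions: PPh3, MeCN, reflux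
Reagents that add atoms: triphenylphosphine, c1ccc(cc1)P(c1ccccc1)c1ccccc1
Why: SN2 quaternization of the phosphine by the primary iodide, the usual way to 3-(alkoxycarbonyl)propyl phosphonium salts.

Step 12
Reactants: 15 2α-(tert-butyldiphenylsilyloxy)-8β-(triethylsilyloxy)-12,13,14,15,16,17-hexanorlabd-6-en-11-al; 19 [(2S)-4-methoxy-2-methyl-4-oxobutyl]triphenylphosphonium iodide
Product: 21 methyl (11Z,13S)-2α-(tert-butyldiphenylsilyloxy)-8β-(triethylsilyloxy)-17-norlabda-6,11-dien-15-oate, via phosphorus ylide 20 (not isolated)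
Conditions: 19 (2 equiv), NaN(SiMe3)2, THF, −78 to 0 °C; then 15, −78 °C to rt
Reagents that add atoms: none
Why: Wittig olefination with the non-stabilized ylide, formed at the phosphonium α-carbon and not at the less acidic ester α-carbon, joins C11 to C12 and brings in C13 with its configuration intact, the alkene geometry being irrelevant because the bond is hydrogenated next.

Step 13
Reactants: 21 methyl (11Z,13S)-2α-(tert-butyldiphenylsilyloxy)-8β-(triethylsilyloxy)-17-norlabda-6,11-dien-15-oate
Product: 23 methyl (13R)-2α-(tert-butyldiphenylsilyloxy)-8β-hydroxy-17-norlabdan-15-oate, via saturated bis-silyl ether 22 (not isolated)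
Conditions: H2 (4 bar), PtO2, EtOAc, rt; filter; then PPTS, MeOH, rt to 40 °C
Reagents that add atoms: none
Why: Heterogeneous hydrogenation over platinum, chosen over palladium because it rarely migrates double bonds and so protects the allylic centers C5, C9 and C13, saturates both disubstituted alkenes, and mild acid methanolysis then removes the triethylsilyl ether far faster than the TBDPS ether.

Step 14
Reactants: 23 methyl (13R)-2α-(tert-butyldiphenylsilyloxy)-8β-hydroxy-17-norlabdan-15-oate
Product: 24 methyl (13R)-2α-(tert-butyldiphenylsilyloxy)-8-oxo-17-norlabdan-15-oate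
Conditions: Dess–Martin periodinane, NaHCO3, CH2Cl2, rt
Reagents that add atoms: none
Why: Dess–Martin oxidation of the axial secondary alcohol gives the C8 ketone, in which C9 keeps its stable configuration with the side chain equatorial.

Step 15
Reactants: 24 methyl (13R)-2α-(tert-butyldiphenylsilyloxy)-8-oxo-17-norlabdan-15-oate
Product: 25 methyl (13R)-2α-(tert-butyldiphenylsilyloxy)labd-8(17)-en-15-oate
Conditions: Ph3PCH3Br, KOt-Bu, THF, 0 to 50 °C
Reagents that add atoms: methyltriphenylphosphonium bromide, C[P+](c1ccccc1)(c1ccccc1)c1ccccc1.[Br-]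
Why: Wittig methylenation of the hindered ketone with excess ylide is the standard way from an 8-oxolabdane to the exocyclic 8(17)-alkene, it should outpace attack on the methyl ester, and any enolization towards C9 returns the equatorial side chain.

Step 16
Reactants: 25 methyl (13R)-2α-(tert-butyldiphenylsilyloxy)labd-8(17)-en-15-oate
Product: 26 methyl (13R)-2α-hydroxylabd-8(17)-en-15-oate
Conditions: Bu4NF, AcOH, THF, rt to 45 °C
Reagents that add atoms: none
Why: Fluoride-induced desilylation, buffered with acetic acid to spare the methyl ester, frees the equatorial 2α-alcohol without touching the acid-sensitive exocyclic alkene.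

Step 17
Reactants: 26 methyl (13R)-2α-hydroxylabd-8(17)-en-15-oate
Product: 27 methyl (13R)-2-oxolabd-8(17)-en-15-oate
Conditions: Dess–Martin periodinane, NaHCO3, CH2Cl2, rt
Reagents that add atoms: none
Why: Dess–Martin oxidation erases the 2α center, which has done its work as control element, in preparation for its inversion.

Step 18
Reactants: 27 methyl (13R)-2-oxolabd-8(17)-en-15-oate
Product: 29 (13R)-2β-hydroxylabd-8(17)-en-15-oic acid, via 2β-hydroxy ester 28 (not isolated)
Conditions: NaBH4, MeOH/THF, −20 to 0 °C; then LiOH, H2O, rt to 40 °C; 1 M HCl to pH 3 at 0 °C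
Reagents that add atoms: lithium hydroxide, [Li+].[OH-]
Why: Borohydride reduction in which hydride can approach C2 only from the α face, because the β face is screened by the syn-axial C19 and C20 methyl groups, should set the axial 2β-alcohol, and saponification (BAc2) in the same flask then frees the acid.

Step 19
Reactants: 29 (13R)-2β-hydroxylabd-8(17)-en-15-oic acid
Product: 31 (13R)-2β-acetoxylabd-8(17)-en-15-oic acid, via mixed anhydride 30 (not isolated)
Conditions: Ac2O, DMAP, pyridine, rt to 40 °C; then H2O, pyridine, rt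
Reagents that add atoms: acetic anhydride, CC(=O)OC(C)=O
Why: DMAP-catalyzed acetylation of the hindered axial alcohol with excess anhydride also converts the acid into a mixed anhydride, which water cleaves at the acetyl carbonyl during work-up far faster than it could touch the secondary acetate.

Compound list
1 | 2,2-dimethylpent-4-enal | C=CCC(C)(C)C=O | starting material
2 | 1-methoxy-3,3-dimethylhexa-1,5-diene (E/Z mixture, formed in the flask) | COC=CC(C)(C)CC=C | intermediate
3 | 3,3-dimethylhex-5-enal | C=CCC(C)(C)CC=O | intermediate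
4 | allenylboronic acid pinacol ester, 4,4,5,5-tetramethyl-2-(propa-1,2-dien-1-yl)-1,3,2-dioxaborolane | C=C=CB1OC(C)(C)C(C)(C)O1 | starting material
5 | 2-{[(4S)-6,6-dimethylnon-8-en-1-yn-4-yl]oxy}-4,4,5,5-tetramethyl-1,3,2-dioxaborolane (formed in the flask) | C#CC[C@@H](OB1OC(C)(C)C(C)(C)O1)CC(C)(C)CC=C | intermediate
6 | (4S)-6,6-dimethylnon-8-en-1-yn-4-ol | C#CC[C@@H](O)CC(C)(C)CC=C | intermediate
7 | tert-butyl{[(4S)-6,6-dimethylnon-8-en-1-yn-4-yl]oxy}diphenylsilane | C#CC[C@@H](O[Si](c1ccccc1)(c1ccccc1)C(C)(C)C)CC(C)(C)CC=C | intermediate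
8 | [(1E,4S)-4-(tert-butyldiphenylsilyloxy)-2,6,6-trimethylnona-1,8-dien-1-yl]dimethylalane (formed in the flask) | C[Al](C)/C=C(C)/C[C@@H](O[Si](c1ccccc1)(c1ccccc1)C(C)(C)C)CC(C)(C)CC=C | intermediate
9 | methyl (2E,5S)-5-(tert-butyldiphenylsilyloxy)-3,7,7-trimethyldeca-2,9-dienoate | COC(=O)/C=C(C)/C[C@@H](O[Si](c1ccccc1)(c1ccccc1)C(C)(C)C)CC(C)(C)CC=C | intermediate
10 | (E)-but-2-enal (crotonaldehyde) | C/C=C/C=O | starting material
11 | methyl (2E,5S,9E)-5-(tert-butyldiphenylsilyloxy)-3,7,7-trimethyl-11-oxoundeca-2,9-dienoate | COC(=O)/C=C(C)/C[C@@H](O[Si](c1ccccc1)(c1ccccc1)C(C)(C)C)CC(C)(C)C/C=C/C=O | intermediate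
12 | methyl (2E,5R,8E,10E)-5-(tert-butyldiphenylsilyloxy)-3,7,7-trimethyl-11-(triethylsilyloxy)undeca-2,8,10-trienoate | COC(=O)/C=C(C)/C[C@@H](O[Si](c1ccccc1)(c1ccccc1)C(C)(C)C)CC(C)(C)/C=C/C=C/O[Si](CC)(CC)CC | intermediate
13 | methyl 2α-(tert-butyldiphenylsilyloxy)-8β-(triethylsilyloxy)-12,13,14,15,16,17-hexanorlabd-6-en-11-oate | CC[Si](CC)(CC)O[C@H]1C=C[C@H]2C(C)(C)C[C@H](O[Si](c3ccccc3)(c3ccccc3)C(C)(C)C)C[C@]2(C)[C@H]1C(=O)OC | intermediate
14 | 2α-(tert-butyldiphenylsilyloxy)-8β-(triethylsilyloxy)-12,13,14,15,16,17-hexanorlabd-6-en-11-ol | CC[Si](CC)(CC)O[C@H]1C=C[C@H]2C(C)(C)C[C@H](O[Si](c3ccccc3)(c3ccccc3)C(C)(C)C)C[C@]2(C)[C@H]1CO | intermediate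
15 | 2α-(tert-butyldiphenylsilyloxy)-8β-(triethylsilyloxy)-12,13,14,15,16,17-hexanorlabd-6-en-11-al | CC[Si](CC)(CC)O[C@H]1C=C[C@H]2C(C)(C)C[C@H](O[Si](c3ccccc3)(c3ccccc3)C(C)(C)C)C[C@]2(C)[C@H]1C=O | intermediate
16 | (3R)-5-methoxy-3-methyl-5-oxopentanoic acid, methyl hydrogen (R)-3-methylglutarate | OC(=O)C[C@@H](C)CC(=O)OC | starting material
17 | (3S)-5-methoxy-3-methyl-5-oxopentanoyl hypoiodite (formed in the flask) | IOC(=O)C[C@@H](C)CC(=O)OC | intermediate
18 | methyl (3S)-4-iodo-3-methylbutanoate | IC[C@@H](C)CC(=O)OC | intermediate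
19 | [(2S)-4-methoxy-2-methyl-4-oxobutyl]triphenylphosphonium iodide | COC(=O)C[C@H](C)C[P+](c1ccccc1)(c1ccccc1)c1ccccc1.[I-] | intermediate
20 | methyl (3S)-3-methyl-4-(triphenyl-λ5-phosphanylidene)butanoate (formed in the flask) | COC(=O)C[C@H](C)C=P(c1ccccc1)(c1ccccc1)c1ccccc1 | intermediate
21 | methyl (11Z,13S)-2α-(tert-butyldiphenylsilyloxy)-8β-(triethylsilyloxy)-17-norlabda-6,11-dien-15-oate | CC[Si](CC)(CC)O[C@H]1C=C[C@H]2C(C)(C)C[C@H](O[Si](c3ccccc3)(c3ccccc3)C(C)(C)C)C[C@]2(C)[C@H]1/C=C\[C@@H](C)CC(=O)OC | intermediate
22 | methyl (13R)-2α-(tert-butyldiphenylsilyloxy)-8β-(triethylsilyloxy)-17-norlabdan-15-oate (formed in the flask) | CC[Si](CC)(CC)O[C@H]1CC[C@H]2C(C)(C)C[C@H](O[Si](c3ccccc3)(c3ccccc3)C(C)(C)C)C[C@]2(C)[C@H]1CC[C@@H](C)CC(=O)OC | intermediate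
23 | methyl (13R)-2α-(tert-butyldiphenylsilyloxy)-8β-hydroxy-17-norlabdan-15-oate | O[C@H]1CC[C@H]2C(C)(C)C[C@H](O[Si](c3ccccc3)(c3ccccc3)C(C)(C)C)C[C@]2(C)[C@H]1CC[C@@H](C)CC(=O)OC | intermediate
24 | methyl (13R)-2α-(tert-butyldiphenylsilyloxy)-8-oxo-17-norlabdan-15-oate | O=C1CC[C@H]2C(C)(C)C[C@H](O[Si](c3ccccc3)(c3ccccc3)C(C)(C)C)C[C@]2(C)[C@H]1CC[C@@H](C)CC(=O)OC | intermediate
25 | methyl (13R)-2α-(tert-butyldiphenylsilyloxy)labd-8(17)-en-15-oate | C=C1CC[C@H]2C(C)(C)C[C@H](O[Si](c3ccccc3)(c3ccccc3)C(C)(C)C)C[C@]2(C)[C@H]1CC[C@@H](C)CC(=O)OC | intermediate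
26 | methyl (13R)-2α-hydroxylabd-8(17)-en-15-oate | C=C1CC[C@H]2C(C)(C)C[C@H](O)C[C@]2(C)[C@H]1CC[C@@H](C)CC(=O)OC | intermediate
27 | methyl (13R)-2-oxolabd-8(17)-en-15-oate | C=C1CC[C@H]2C(C)(C)CC(=O)C[C@]2(C)[C@H]1CC[C@@H](C)CC(=O)OC | intermediate
28 | methyl (13R)-2β-hydroxylabd-8(17)-en-15-oate (formed in the flask) | C=C1CC[C@H]2C(C)(C)C[C@@H](O)C[C@]2(C)[C@H]1CC[C@@H](C)CC(=O)OC | intermediate
29 | (13R)-2β-hydroxylabd-8(17)-en-15-oic acid | C=C1CC[C@H]2C(C)(C)C[C@@H](O)C[C@]2(C)[C@H]1CC[C@@H](C)CC(=O)O | intermediate
30 | acetic (13R)-2β-acetoxylabd-8(17)-en-15-oic anhydride (formed in the flask) | C=C1CC[C@H]2C(C)(C)C[C@@H](OC(C)=O)C[C@]2(C)[C@H]1CC[C@@H](C)CC(=O)OC(C)=O | intermediate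
31 | (13R)-2β-acetoxylabd-8(17)-en-15-oic acid | C=C1CC[C@H]2C(C)(C)C[C@@H](OC(C)=O)C[C@]2(C)[C@H]1CC[C@@H](C)CC(=O)O | target

Total step count: 19.
Longest linear sequence: 17 steps (steps 1–9 and 12–19, from 1 to 31); the side-chain branch from 16 is steps 10 and 11.

Steps most likely to fail

Step 7. The unactivated β,β-disubstituted enoate may need a temperature at which the ester-exo (cis-fused) transition state competes, helped by the contact between the axial C4 methyl and C20 in the trans chair, and at which the silyl dienol ether slowly desilylates. Fusion selectivity and mass balance would then erode. The fallback raises the reactivity of the dienophile instead of the temperature. Setting out from 12, i-Bu2AlH (CH2Cl2, −78 °C) reduces the enoate to the (2E)-allylic alcohol, (2E,5R,8E,10E)-5-(tert-butyldiphenylsilyloxy)-3,7,7-trimethyl-11-(triethylsilyloxy)undeca-2,8,10-trien-1-ol F1. MnO2 (CH2Cl2, rt) oxidizes it to the trienal F2. The enal has a lower LUMO and a stronger endo preference, so it should undergo the same cycloaddition through the same chair, carbonyl-endo transition state in toluene at 60–100 °C. This gives aldehyde 15 directly, where the fallback comes back to the route; steps 8 and 9 are then not needed.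

Step 12. The ylide may act as a base on the hindered aldehyde, deprotonating C9 with β-elimination of the C8 silyloxy group or epimerization, or it may add too slowly because both partners are branched next to the reacting carbons. The fallback is a Julia–Kocienski olefination run under Barbier conditions. Setting out from iodide 18, 1-phenyl-1H-tetrazole-5-thiol and K2CO3 in acetone give the sulfide, methyl (3S)-3-methyl-4-[(1-phenyl-1H-tetrazol-5-yl)sulfanyl]butanoate F3. (NH4)6Mo7O24 and H2O2 in EtOH oxidize it to the sulfone F4. KN(SiMe3)2 is then added at −78 °C to a mixture of F4 and 15 in DME, so that the aldehyde never meets an excess of base, and the (11E)-alkene F5 should result. Hydrogenation of F5 under the conditions of step 13 gives 22, where the fallback comes back to the route.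

Step 2. Facial discrimination by the phosphoric acid may be incomplete for this β-quaternary aliphatic aldehyde, and an uncatalyzed background addition would lower the enantiomeric purity on which the absolute configuration of the whole ring system depends. The fallback takes the carbinol center from a resolved epoxide. Setting out from 3, Corey–Chaykovsky methylenation (trimethylsulfonium iodide, n-BuLi, THF, −10 °C) gives the racemic epoxide, 2-(2,2-dimethylpent-4-en-1-yl)oxirane F6. Jacobsen hydrolytic kinetic resolution with (S,S)-N,N'-bis(3,5-di-tert-butylsalicylidene)-1,2-cyclohexanediaminocobalt acetate, (S,S)-(salen)Co(OAc), a complex of trivalent cobalt (0.5 mol%), and 0.55 equiv of water should hydrolyze the (R)-epoxide and leave the (S)-epoxide F7. Lithium acetylide–ethylenediamine complex in DMSO opens F7 at its CH2 terminus without touching the stereocenter and gives alcohol 6, where the fallback comes back to the route.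

Further compounds
F1 | step 7 | (2E,5R,8E,10E)-5-(tert-butyldiphenylsilyloxy)-3,7,7-trimethyl-11-(triethylsilyloxy)undeca-2,8,10-trien-1-ol | OC/C=C(C)/C[C@@H](O[Si](c1ccccc1)(c1ccccc1)C(C)(C)C)CC(C)(C)/C=C/C=C/O[Si](CC)(CC)CC
F2 | step 7 | (2E,5R,8E,10E)-5-(tert-butyldiphenylsilyloxy)-3,7,7-trimethyl-11-(triethylsilyloxy)undeca-2,8,10-trienal | O=C/C=C(C)/C[C@@H](O[Si](c1ccccc1)(c1ccccc1)C(C)(C)C)CC(C)(C)/C=C/C=C/O[Si](CC)(CC)CC
F3 | step 12 | methyl (3S)-3-methyl-4-[(1-phenyl-1H-tetrazol-5-yl)sulfanyl]butanoate | COC(=O)C[C@H](C)CSc1nnnn1-c1ccccc1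
F4 | step 12 | methyl (3S)-3-methyl-4-[(1-phenyl-1H-tetrazol-5-yl)sulfonyl]butanoate | COC(=O)C[C@H](C)CS(=O)(=O)c1nnnn1-c1ccccc1
F5 | step 12 | methyl (11E,13S)-2α-(tert-butyldiphenylsilyloxy)-8β-(triethylsilyloxy)-17-norlabda-6,11-dien-15-oate | CC[Si](CC)(CC)O[C@H]1C=C[C@H]2C(C)(C)C[C@H](O[Si](c3ccccc3)(c3ccccc3)C(C)(C)C)C[C@]2(C)[C@H]1/C=C/[C@@H](C)CC(=O)OC
F6 | step 2 | racemic 2-(2,2-dimethylpent-4-en-1-yl)oxirane | C=CCC(C)(C)CC1CO1
F7 | step 2 | (2S)-2-(2,2-dimethylpent-4-en-1-yl)oxirane | C=CCC(C)(C)C[C@H]1CO1
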